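The route rests on opening the pyrrole ring of the indole (N1, C2, C3, C3a, C7a) across C3–C3a and N1–C2. Because C3 carries a CH(CH2OH) carbon, the target is a β-branched tryptophol. A Fischer indolization of 4-bromophenylhydrazine with a 3-substituted 4-hydroxybutanal, held as its γ-lactol, fuses that ring onto the arene in one operation and leaves the stereocentre and the free primary alcohol in place. The precursor is a tetrahydrofuran-2-ol bearing a 2-hydroxypropan-2-yl group at C4 with (S) configuration; its stereocentre comes from a rhodium-catalysed conjugate addition. Bromine at C5 is later exchanged for prenyl, and the primary alcohol is palmitoylated last.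

Key step: step 4

Remark 1: the ligand antipode in step 1 is assigned from the usual facial model for Rh/BINAP additions to cyclic Z-enones and enoates; the configuration should be confirmed on 3 and the other antipode used if the sense is reversed.
Remark 2: lactol 5 is drawn closed through the primary oxygen; every ring–chain tautomer of its hydroxy aldehyde feeds the same hydrazone, and the hydrazine is used as its commercial hydrochloride, which supplies the acid.

Step 1
Reactants: 1 2(5H)-furanone; 2 potassium trifluoro(prop-1-en-2-yl)borate
Product: 3 (R)-4-(prop-1-en-2-yl)dihydrofuran-2(3H)-one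
Conditions: [Rh(cod)2]BF4 (3 mol%), (R)-BINAP (3.3 mol%), toluene/H2O (20:1), 105 °C
Reagents that add atoms: none
Why: Hayashi–Miyaura-type Rh(I)-catalysed asymmetric 1,4-addition, in which the alkenyl–rhodium species formed by transmetalation inserts the lactone C=C on the face left open by the (R)-BINAP ligand and water releases the product from the oxa-π-allyl rhodium, so that the C4 stereocentre is set under catalyst control.

Step 2
Reactants: 3 (R)-4-(prop-1-en-2-yl)dihydrofuran-2(3H)-one
Product: 4 (S)-4-(2-hydroxypropan-2-yl)dihydrofuran-2(3H)-one
Conditions: Co(acac)2 (20 mol%), PhSiH3 (2.5 equiv), O2 (1 atm), THF, 23 °C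
Reagents that add atoms: dioxygen, O=O
Why: Mukaiyama hydration (cobalt-catalysed hydrogen-atom transfer), in which H is delivered to the terminal CH2, the tertiary radical is trapped by O2 and the peroxide is reduced by the silane, giving the Markovnikov tertiary alcohol without touching C4 or the lactone (the descriptor changes from R to S only because the priorities change).

Step 3
Reactants: 4 (S)-4-(2-hydroxypropan-2-yl)dihydrofuran-2(3H)-one
Product: 5 (4S)-4-(2-hydroxypropan-2-yl)tetrahydrofuran-2-ol (anomeric mixture)
Conditions: DIBAL-H (2.2 equiv), CH2Cl2, −78 °C; aq. Rochelle salt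
Reagents that add atoms: none
Why: DIBAL-H half-reduction of a γ-lactone, which stops at the tetrahedral aluminium hemiacetal at −78 °C after the first equivalent has been consumed by the tertiary hydroxyl, and any migration of the lactone onto the tertiary oxygen beforehand is harmless because both lactones reduce to ring tautomers of one hydroxy aldehyde.

Step 4
Reactants: 5 (4S)-4-(2-hydroxypropan-2-yl)tetrahydrofuran-2-ol; 6 4-bromophenylhydrazine hydrochloride
Product: 9 (S)-2-(5-bromo-1H-indol-3-yl)-3-methylbutane-1,3-diol, via 4-bromophenylhydrazine free base 7 (not isolated), via open-chain arylhydrazone 8 (not isolated)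
Conditions: 5 added slowly to 6 (1.1 equiv), degassed DMA/H2O (1:1), N2, 85 °C
Reagents that add atoms: none
Why: This is a Fischer indole synthesis on a lactol (the tryptophol variant): 5 equilibrates with its open 4-hydroxy aldehyde, which condenses with 7 to hydrazone 8, protonated 8 tautomerises to the ene-hydrazine through its only α-CH2, and a [3,3]-sigmatropic shift joins that carbon to an ortho carbon of the arene (C3–C3a). Rearomatisation gives an ortho-aminoaryl iminium ion, the aniline nitrogen adds to the iminium carbon in a 5-exo-trig closure (N1–C2), and loss of ammonia aromatises the pyrrole ring. No stereocentre is created, and the existing one lies one carbon beyond the ene-hydrazine, is never sp2-hybridised and should be carried through unchanged. Regiochemistry needs no control, since the two ortho positions of the para-substituted hydrazine are equivalent (bromine ends at C5) and the aldehyde has a single enolisable position (C2 stays unsubstituted). The selectivity that needs care is survival of the tertiary carbinol next to the new indole: the only acid is the one equivalent of HCl carried by the hydrazine, it is neutralised by the ammonia released as the indole forms, and the water-rich medium returns any tertiary cation to the alcohol. The slight excess of 6 and the slow addition of 5 suppress oxa-Pictet–Spengler capture of unreacted aldehyde by the product.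

Step 5
Reactants: 9 (S)-2-(5-bromo-1H-indol-3-yl)-3-methylbutane-1,3-diol; 10 prenylboronic acid pinacol ester
Product: 11 (S)-3-methyl-2-[5-(3-methylbut-2-en-1-yl)-1H-indol-3-yl]butane-1,3-diol
Conditions: Pd-PEPPSI-IPent (3 mol%), 5 M aq. KOH (4 equiv), THF, 70 °C
Reagents that add atoms: none
Why: Suzuki–Miyaura allyl–aryl coupling, in which the very bulky IPent carbene ligand makes the prenyl group bind palladium through its unsubstituted CH2 terminus after oxidative addition into C5–Br and transmetalation, so that reductive elimination should give the linear prenyl arene and not the 1,1-dimethylallyl isomer, while aqueous hydroxide is compatible with the free N–H and both hydroxyls.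

Step 6
Reactants: 11 (S)-3-methyl-2-[5-(3-methylbut-2-en-1-yl)-1H-indol-3-yl]butane-1,3-diol; 12 palmitoyl chloride
Product: 13 (S)-3-hydroxy-3-methyl-2-[5-(3-methylbut-2-en-1-yl)-1H-indol-3-yl]butyl hexadecanoate
Conditions: 12 (1.05 equiv), pyridine, CH2Cl2, −20 → 0 °C
Reagents that add atoms: none
Why: Nucleophilic acyl substitution (O-acylation with an acid chloride in pyridine), in which the unhindered primary hydroxyl reacts far faster than the tertiary hydroxyl or the indole N–H, which is not acylated without deprotonation or DMAP, so that one equivalent of acid chloride at low temperature should give the mono-ester.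

Compound list
1 | 2(5H)-furanone | O=C1OCC=C1 | starting material
2 | potassium trifluoro(prop-1-en-2-yl)borate (potassium isopropenyltrifluoroborate) | [K+].C=C(C)[B-](F)(F)F | starting material
3 | (R)-4-(prop-1-en-2-yl)dihydrofuran-2(3H)-one | O1C[C@H](CC1=O)C(C)=C | intermediate
4 | (S)-4-(2-hydroxypropan-2-yl)dihydrofuran-2(3H)-one | O1C[C@H](CC1=O)C(C)(C)O | intermediate
5 | (4S)-4-(2-hydroxypropan-2-yl)tetrahydrofuran-2-ol, anomeric mixture | O1C[C@H](CC1O)C(C)(C)O | intermediate
6 | 4-bromophenylhydrazine hydrochloride | Cl.NNc1ccc(Br)cc1 | starting material
7 | 4-bromophenylhydrazine (free base, not isolated) | NNc1ccc(Br)cc1 | intermediate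
8 | (3S)-4-hydroxy-3-(hydroxymethyl)-4-methylpentanal 4-bromophenylhydrazone (not isolated) | OC[C@H](CC=NNc1ccc(Br)cc1)C(C)(C)O | intermediate
9 | (S)-2-(5-bromo-1H-indol-3-yl)-3-methylbutane-1,3-diol | OC[C@H](c1c[nH]c2ccc(Br)cc12)C(C)(C)O | intermediate
10 | prenylboronic acid pinacol ester, 4,4,5,5-tetramethyl-2-(3-methylbut-2-en-1-yl)-1,3,2-dioxaborolane | CC(C)=CCB1OC(C)(C)C(C)(C)O1 | starting material
11 | (S)-3-methyl-2-[5-(3-methylbut-2-en-1-yl)-1H-indol-3-yl]butane-1,3-diol | OC[C@H](c1c[nH]c2ccc(CC=C(C)C)cc12)C(C)(C)O | intermediate
12 | palmitoyl chloride (hexadecanoyl chloride) | CCCCCCCCCCCCCCCC(=O)Cl | starting material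
13 | (S)-3-hydroxy-3-methyl-2-[5-(3-methylbut-2-en-1-yl)-1H-indol-3-yl]butyl hexadecanoate | CCCCCCCCCCCCCCCC(=O)OC[C@H](c1c[nH]c2ccc(CC=C(C)C)cc12)C(C)(C)O | target

Total step count: 6. Longest linear sequence: 6 steps (1 → 3 → 4 → 5 → 9 → 11 → 13).

Steps most likely to fail

Step 4. Under the acid needed for the [3,3] shift of the electron-poor bromophenylhydrazone, the tertiary carbinol may ionise. That would lead to dehydration, or to a hydride shift towards the indol-3-yl carbon with loss of the stereocentre. The product may also be consumed by condensation with unreacted aldehyde. The fallback replaces the acid-mediated rearrangement by a base-mediated palladium annulation; it sets out from 5 and comes back at 9. Lactol 5 would be heated with 4-bromo-2-iodoaniline, Pd(OAc)2 and DABCO in DMF at 85 °C. The open aldehyde should condense to the N-(4-bromo-2-iodophenyl) imine of (3S)-4-hydroxy-3-(hydroxymethyl)-4-methylpentanal F1. Its enamine tautomer should undergo oxidative addition at the C–I bond only, and an intramolecular Heck cyclisation would form the same C3–C3a bond. Double-bond isomerisation then gives 9 without any acid.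

Step 1. Insertion of the poorly electrophilic five-membered lactone into the alkenyl–rhodium bond may be slow, the α-branched alkenylborate may protodeboronate first, or facial discrimination may be insufficient. The fallback replaces catalyst control by substrate control through a removable acetal auxiliary. It does not set out from 1 but from its purchasable chiral acetal analogue, (5S)-5-(d-menthyloxy)furan-2(5H)-one F2 (taking the place of 1 and 2), and comes back at 3. Copper-catalysed addition of isopropenylmagnesium bromide (CuBr·SMe2, TMSCl, THF, −78 °C) should occur anti to the menthyloxy group and give the trans adduct (4R,5S)-5-(d-menthyloxy)-4-(prop-1-en-2-yl)dihydrofuran-2(3H)-one F3. NaBH4 in aqueous KOH should then open the acylal and reduce the liberated aldehyde as it forms. On acidification the hydroxy acid closes to 3 and (+)-menthol is recovered.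

Step 5. Transmetalation and reductive elimination may take the γ-selective course and give the branched 1,1-dimethylallyl isomer, the allylic boronate may protodeboronate in aqueous base, or the indole N–H may inhibit the catalyst or be arylated. The fallback introduces an unsubstituted allyl group, whose two termini are identical, and builds the trisubstituted alkene afterwards; it sets out from 9 and comes back at 11. Suzuki coupling of 9 with allylboronic acid pinacol ester (Pd(dppf)Cl2, CsF, THF, 70 °C) should give (S)-2-(5-allyl-1H-indol-3-yl)-3-methylbutane-1,3-diol F4. Olefin cross-metathesis of F4 with excess 2-methylbut-2-ene (Grubbs second-generation catalyst, CH2Cl2, 40 °C) should exchange the terminal CH2 for an isopropylidene group and give 11.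

Further compounds
F1 | step 4 | N-(4-bromo-2-iodophenyl) imine of (3S)-4-hydroxy-3-(hydroxymethyl)-4-methylpentanal | OC[C@H](CC=Nc1ccc(Br)cc1I)C(C)(C)O
F2 | step 1 | (5S)-5-{[(1S,2R,5S)-2-isopropyl-5-methylcyclohexyl]oxy}furan-2(5H)-one | O1[C@H](O[C@H]2C[C@@H](C)CC[C@@H]2C(C)C)C=CC1=O
F3 | step 1 | (4R,5S)-5-{[(1S,2R,5S)-2-isopropyl-5-methylcyclohexyl]oxy}-4-(prop-1-en-2-yl)dihydrofuran-2(3H)-one | O1[C@H](O[C@H]2C[C@@H](C)CC[C@@H]2C(C)C)[C@H](CC1=O)C(C)=C
F4 | step 5 | (S)-2-(5-allyl-1H-indol-3-yl)-3-methylbutane-1,3-diol | OC[C@H](c1c[nH]c2ccc(CC=C)cc12)C(C)(C)O
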